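## Structural features

The target is a flavanone whose ring B is not an arene but a 2-methoxy-1,4-benzoquinone, joined through the quinone carbon C1' (between C2'–H and the C6' carbonyl) to C2 of the chroman-4-one. Ring A is a hexasubstituted benzene fused to the dihydropyranone ring C and carries, in sequence, the 5-OH hydrogen-bonded to the C4 carbonyl, a methyl on C6, a methoxy on C7 and a methyl on C8. C2 is the only stereocentre, it is S, and it has no stereogenic neighbour, so the task is to obtain one absolute configuration and not lose it. That centre is fragile because it carries the ring oxygen O1 beta to the C4 ketone: any base that enolises C3 expels the ring A phenoxide (retro-oxa-Michael), and the chalcone recloses as a racemate. The methoxyquinone is a vinylogous ester and an oxidant, attacked by nucleophiles, bases, hydride donors and zerovalent palladium, so it can only be unveiled in the last step. The skeleton is that of a citrus flavanone, so the real difficulty lies in three methyl groups on the crowded ring A (on C6, C8 and O7) and in a late, site-selective oxidation of ring B that spares C2. The key step exploits that C6 and C8 are the only C–H positions of ring A and stand ortho and para to the 5-OH: both can be iodinated selectively, and each C–I bond can then be exchanged for C–CH3 under zerovalent palladium without base. The endgame exploits that the 3'-hydroxy-4'-methoxyphenyl ring of the chiral-pool flavanone has a free position C6' para to its hydroxyl, exactly where a para-selective phenol oxidation places the second carbonyl.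

## Logic of the disconnections

16 ⇒ 14 + 15. The C6'=O bond is removed and the C3' carbonyl is returned to a phenol. The quinone goes first because nothing upstream tolerates it (zerovalent palladium reduces it, ester-cleaving nucleophiles add to it). The gain is a stable bis-phenol. The forward step must place oxygen only at C6' and leave the chelated, fully substituted ring A phenol alone; 15 abstracts hydrogen from the non-chelated phenol and couples at its free para carbon.

14 ⇒ 12. The O5–acyl and O3'–acyl bonds are restored. The acetates are needed upstream: the one on ring B keeps electrophilic iodine out of that ring, the one on O5 turns an iodophenol into an ordinary aryl iodide. The forward step must cleave two aryl esters without enolising C3.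

12 ⇒ 9 + 10. The C6–CH3 and C8–CH3 bonds are cut. This is the strategic cut: without the two C-methyl groups ring A is that of a natural 5,7-dioxygenated flavanone, so skeleton and C2 come from one purchasable compound, and these are the only two skeletal bonds the synthesis forms. The forward step must couple twice at positions each flanked by two oxygen substituents, without base. The neutral tin donor 10 meets this; a boron methyl donor does not, because it transmetalates only with carbonate or fluoride, which would cleave the acetates and open ring C.

9 ⇒ 8 + 4. The O5–acetyl bond is cut. Acylation is placed after iodination so that the free 5-OH can still activate ring A. The forward step must acylate a hydrogen-bonded, ortho-iodinated phenol under amine conditions too weak to enolise C3.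

8 ⇒ 5 + 6. The C6–I and C8–I bonds are cut. Both carbons are ortho or para to the free 5-OH, so electrophilic substitution with 6 reaches them. The forward step must halogenate ring A twice and ring B not at all, which is why no acid activator is used.

5 ⇒ 3 + 4. The O3'–acetyl bond is cut. The forward step must acylate the free ring B phenol and leave the chelated 5-OH, which stoichiometric 4 at low temperature should do.

3 ⇒ 1 + 2. The O7–CH3 bond is cut, which leads to the chiral-pool flavanone 1. The forward step must alkylate the most acidic of three phenols without base; a Mitsunobu etherification with 2 selects by acidity in a neutral medium.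

## Other disconnections considered

Alternative 1: The cut goes through ring A at C5–C6 and C7–C8, so ring A is assembled from a four-carbon and a two-carbon piece around an ether oxygen that already holds C2. The forward key step is a Danheiser benzannulation: methyl (3S)-3-[3-(benzyloxy)-4-methoxyphenyl]-3-[(2-methyl-3-oxocyclobut-1-en-1-yl)oxy]propanoate A2 is heated with 1-methoxyprop-1-yne A3. A2 opens to a vinylketene, this adds A3 in a [2+2] sense, and the new vinylcyclobutenone opens and recloses by 6π electrocyclisation to the phenol methyl (3S)-3-[3-(benzyloxy)-4-methoxyphenyl]-3-(5-hydroxy-3-methoxy-2,4-dimethylphenoxy)propanoate A1.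
- In favour: the mechanism fixes the place of every ring A substituent (the methyl-bearing carbon of A3 bonds to the ketene carbon, which becomes C5). Both C-methyl groups, the O7 methyl and the free C5 hydroxyl arrive in one thermal, reagent-free step. On regiochemical certainty and on freedom from a toxic methyl donor it is the better plan.
- Against: C2 must be made by asymmetric synthesis and then carried as a benzylic ether beta to an ester through prolonged heating, where beta-elimination would destroy it. A2 needs a vinylogous esterification with a secondary benzylic alcohol. A1 still lacks ring C, which must be closed by acylation at C4a under acid that can ionise the benzylic C–O bond, before debenzylation and the same final oxidation.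
- Comparison: the benzannulation forms two skeletal bonds and a ring where the chosen coupling forms two bonds and no ring, so it is the more constructive step. It costs roughly twice the steps and a stereocentre that is made and then exposed, whereas the chosen plan buys C2 and only has to guard it.

Alternative 2: The cut removes ring B. In the locants of the phenol (2S)-5-(benzyloxy)-2-(2-hydroxy-4,5-dimethoxyphenyl)-7-methoxy-6,8-dimethylchroman-4-one A4, the bonds C1'–C2', C2'–C3' and C5'–C6' are disconnected. The forward key step is a Dötz benzannulation: the terminal alkyne of (2S)-5-(benzyloxy)-2-ethynyl-7-methoxy-6,8-dimethylchroman-4-one A5 inserts into pentacarbonyl[methoxy(1-methoxyvinyl)carbene]chromium A6, (CO)5Cr=C(OMe)C(OMe)=CH2, a complex of zerovalent chromium. Insertion of one CO ligand and electrocyclisation then give A4 with the large alkyne substituent ortho to the new hydroxyl.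
- In favour: ring B arrives as a para-methoxyphenol, at the hydroquinone oxidation level. The quinone then follows by oxidative demethylation, which is more dependable than para-oxidation of a mono-phenol; on this point it is the better plan. The regiochemistry with a terminal alkyne is secure, and the endgame (debenzylation, oxidation) equals the two closing steps of the chosen plan.
- Against: A5 is a propargylic aryl ether beta to a ketone. It needs a fully substituted ring A made from scratch and an enantioselective construction of C2, and it is at least as prone to retro-oxa-Michael opening as the flavanone. A6 is a thermally delicate, stoichiometric chromium reagent.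
- Comparison: three bonds and a ring are formed in one step, more than the chosen coupling achieves. The whole chromanone must be synthesised first, so the route is far longer and stereocontrol comes from a reagent rather than from the chiral pool.

Alternative 3: The cut is the aryl ether bond O1–C8a. Forward: (1S,3S)-1-[6-(benzyloxy)-2-bromo-4-methoxy-3,5-dimethylphenyl]-3-[3-(benzyloxy)-4-methoxyphenyl]propane-1,3-diol A8 is cyclised by intramolecular C–O coupling (zerovalent palladium with a bulky di-tert-butyl biaryl phosphine and a carbonate base). The product is (2S,4S)-5-(benzyloxy)-2-[3-(benzyloxy)-4-methoxyphenyl]-7-methoxy-6,8-dimethylchroman-4-ol A7. Only the C2 hydroxyl can close a six-membered ring, and the C2–O bond is not touched at carbon, so the configuration is retained.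
- In favour: ring C is closed with C4 at the alcohol level, so no enolisable ketone is present and racemisation by ring opening is impossible during the closure. In stereochemical security at this stage it is equal to or better than the chosen plan. It is also convergent and needs no site-selective halogenation of a two-ring substrate.
- Against: the bromide is flanked by the C8 methyl and the C4 side chain on an electron-rich ring, and the secondary benzylic alkoxide on palladium has a beta-hydrogen. Beta-hydride elimination with hydrodebromination therefore competes with C–O reductive elimination. After A7 the route still needs C4 oxidation, removal of two benzyl groups (hydrogenolysis can also cleave the benzylic C2–O1 bond) and the ring B oxidation, and the final flavanone regains its base sensitivity.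
- Comparison: it closes a ring and forms one bond, and it sets two stereocentres of which one is discarded. The chosen plan reaches the same ring C for nothing and is much shorter.

Key step: step 5

Remark: (2S)-hesperetin 1 is taken as a purchasable single enantiomer (it is also released from hesperidin by enzymatic deglycosylation, which leaves C2 untouched).
Remark: in the twofold steps 3, 5 and 6 the half-reacted species is numbered as a non-isolated intermediate and drawn as the isomer expected to form first; the other order of events leads to the same product.

Step 1
Reactants: 1 (2S)-hesperetin; 2 methanol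
Product: 3 (2S)-5-hydroxy-2-(3-hydroxy-4-methoxyphenyl)-7-methoxychroman-4-one
Conditions: MeOH (1.05 equiv), PPh3 (1.1 equiv), diisopropyl azodicarboxylate (DIAD, 1.1 equiv), THF, 0 °C to rt
Reagents that add atoms: methanol, SMILES CO
Why: Mitsunobu etherification; the betaine deprotonates the most acidic phenol, the 7-OH para to the C4 carbonyl, whose phenoxide is methylated by the methoxyphosphonium ion, while the chelated 5-OH and the less acidic 3'-OH should stay free, and the neutral medium cannot open ring C.

Step 2
Reactants: 3 (2S)-5-hydroxy-2-(3-hydroxy-4-methoxyphenyl)-7-methoxychroman-4-one; 4 acetic anhydride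
Product: 5 (2S)-2-(3-acetoxy-4-methoxyphenyl)-5-hydroxy-7-methoxychroman-4-one
Conditions: Ac2O (1.1 equiv), pyridine, CH2Cl2, 0 °C
Reagents that add atoms: acetic anhydride, SMILES CC(=O)OC(C)=O
Why: Selective O-acylation; the free ring B phenol reacts, whereas the 5-OH is locked in its hydrogen bond to C4=O and needs DMAP and excess anhydride.

Step 3
Reactants: 5 (2S)-2-(3-acetoxy-4-methoxyphenyl)-5-hydroxy-7-methoxychroman-4-one; 6 N-iodosuccinimide
Product: 8 (2S)-2-(3-acetoxy-4-methoxyphenyl)-5-hydroxy-6,8-diiodo-7-methoxychroman-4-one, via 6-iodo monoiodide 7 (not isolated)
Conditions: NIS (2.2 equiv), DMF, 0 °C to rt, dark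
Reagents that add atoms: N-iodosuccinimide, SMILES O=C1CCC(=O)N1I
Why: Electrophilic aromatic iodination ortho and para to the free 5-OH of the phloroglucinol-type ring A; ring B has only an anisole-type methoxy group next to an electron-withdrawing acetate and, with no acid activator present, should not react.

Step 4
Reactants: 8 (2S)-2-(3-acetoxy-4-methoxyphenyl)-5-hydroxy-6,8-diiodo-7-methoxychroman-4-one; 4 acetic anhydride
Product: 9 (2S)-5-acetoxy-2-(3-acetoxy-4-methoxyphenyl)-6,8-diiodo-7-methoxychroman-4-one
Conditions: Ac2O (3 equiv), pyridine, DMAP (0.1 equiv), CH2Cl2, 0 °C to rt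
Reagents that add atoms: acetic anhydride, SMILES CC(=O)OC(C)=O
Why: DMAP-catalysed acylation of the chelated phenol, made more acidic by the ortho iodine; pyridine and DMAP at room temperature are too weak to enolise C3, so ring C and C2 should be unaffected.

Step 5
Reactants: 9 (2S)-5-acetoxy-2-(3-acetoxy-4-methoxyphenyl)-6,8-diiodo-7-methoxychroman-4-one; 10 tetramethyltin
Product: 12 (2S)-5-acetoxy-2-(3-acetoxy-4-methoxyphenyl)-7-methoxy-6,8-dimethylchroman-4-one, via 8-methyl monoiodide 11 (not isolated)
Conditions: Me4Sn (6 equiv), Pd(PPh3)4 (10 mol %), CuI (20 mol %), degassed NMP, 90 °C, sealed tube; aqueous KF work-up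
Reagents that add atoms: tetramethyltin, SMILES C[Sn](C)(C)C
Why: Twofold Stille methylation, the closest known reaction type being the palladium-catalysed coupling of aryl iodides with Me4Sn. Zerovalent palladium inserts into each C–I bond, a methyl group passes from tin to divalent palladium with loss of Me3SnI, and reductive elimination forms C6–CH3 and C8–CH3; the cycle runs twice per molecule through the mono-methyl iodide 11. No ring is closed and no stereocentre is created; C2 is only carried through. The step needs chemoselectivity for C–I over the two aryl acetates and the ketone, which the neutral tin reagent provides, and it needs the absence of base so that C3 is never enolised and ring C cannot open. Both iodides lie between two oxygen substituents, but methyl is the smallest transferable group and all four groups on tin are the same. CuI takes up free PPh3 and so speeds the slow methyl transmetalation, and NMP replaces DMF because it cannot release a secondary amine on heating. The 5-O-acetyl group keeps ring A from behaving as an iodophenol, whose dienone tautomer could pass positive iodine to phosphine, and it lowers the electron density so that oxidative addition is easier.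

Step 6
Reactants: 12 (2S)-5-acetoxy-2-(3-acetoxy-4-methoxyphenyl)-7-methoxy-6,8-dimethylchroman-4-one; 2 methanol
Product: 14 (2S)-5-hydroxy-2-(3-hydroxy-4-methoxyphenyl)-7-methoxy-6,8-dimethylchroman-4-one, via 5-monoacetate 13 (not isolated)
Conditions: NH4OAc (8 equiv), MeOH, rt
Reagents that add atoms: none
Why: Near-neutral transesterification of aryl acetates to methanol promoted by NH4OAc; the medium is too weakly basic to enolise C3, so both phenols should be released without ring opening.

Step 7
Reactants: 14 (2S)-5-hydroxy-2-(3-hydroxy-4-methoxyphenyl)-7-methoxy-6,8-dimethylchroman-4-one; 15 Fremy's salt (potassium nitrosodisulfonate)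
Product: 16 2-[(2S)-5-hydroxy-7-methoxy-6,8-dimethyl-4-oxochroman-2-yl]-5-methoxycyclohexa-2,5-diene-1,4-dione
Conditions: (KSO3)2NO (2.5 equiv), KH2PO4/K2HPO4 buffer pH 6.5, acetone–H2O, 0 °C to rt
Reagents that add atoms: Fremy's salt, (KSO3)2NO, SMILES [K+].[K+].[O]N(S(=O)(=O)[O-])S(=O)(=O)[O-]
Why: Teuber oxidation; one nitroxyl radical abstracts the hydrogen of the 3'-OH, a second couples through oxygen at the free para carbon C6', and loss of imidodisulfonate leaves the C6' carbonyl. The 5-OH is hydrogen-bonded on an acyl-substituted ring with no free position and should be spared, and the near-neutral buffer leaves C2 alone.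

## Compound list

1 | (2S)-hesperetin | COc1ccc(cc1O)[C@@H]2CC(=O)c3c(O)cc(O)cc3O2 | starting material
2 | methanol | CO | starting material
3 | (2S)-5-hydroxy-2-(3-hydroxy-4-methoxyphenyl)-7-methoxychroman-4-one | COc1ccc(cc1O)[C@@H]2CC(=O)c3c(O)cc(OC)cc3O2 | intermediate
4 | acetic anhydride | CC(=O)OC(C)=O | starting material
5 | (2S)-2-(3-acetoxy-4-methoxyphenyl)-5-hydroxy-7-methoxychroman-4-one | COc1ccc(cc1OC(C)=O)[C@@H]2CC(=O)c3c(O)cc(OC)cc3O2 | intermediate
6 | N-iodosuccinimide | O=C1CCC(=O)N1I | starting material
7 | (2S)-2-(3-acetoxy-4-methoxyphenyl)-5-hydroxy-6-iodo-7-methoxychroman-4-one (transient in step 3) | COc1ccc(cc1OC(C)=O)[C@@H]2CC(=O)c3c(O)c(I)c(OC)cc3O2 | intermediate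
8 | (2S)-2-(3-acetoxy-4-methoxyphenyl)-5-hydroxy-6,8-diiodo-7-methoxychroman-4-one | COc1ccc(cc1OC(C)=O)[C@@H]2CC(=O)c3c(O)c(I)c(OC)c(I)c3O2 | intermediate
9 | (2S)-5-acetoxy-2-(3-acetoxy-4-methoxyphenyl)-6,8-diiodo-7-methoxychroman-4-one | COc1ccc(cc1OC(C)=O)[C@@H]2CC(=O)c3c(OC(C)=O)c(I)c(OC)c(I)c3O2 | intermediate
10 | tetramethyltin | C[Sn](C)(C)C | starting material
11 | (2S)-5-acetoxy-2-(3-acetoxy-4-methoxyphenyl)-6-iodo-7-methoxy-8-methylchroman-4-one (transient in step 5) | COc1ccc(cc1OC(C)=O)[C@@H]2CC(=O)c3c(OC(C)=O)c(I)c(OC)c(C)c3O2 | intermediate
12 | (2S)-5-acetoxy-2-(3-acetoxy-4-methoxyphenyl)-7-methoxy-6,8-dimethylchroman-4-one | COc1ccc(cc1OC(C)=O)[C@@H]2CC(=O)c3c(OC(C)=O)c(C)c(OC)c(C)c3O2 | intermediate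
13 | (2S)-5-acetoxy-2-(3-hydroxy-4-methoxyphenyl)-7-methoxy-6,8-dimethylchroman-4-one (transient in step 6) | COc1ccc(cc1O)[C@@H]2CC(=O)c3c(OC(C)=O)c(C)c(OC)c(C)c3O2 | intermediate
14 | (2S)-5-hydroxy-2-(3-hydroxy-4-methoxyphenyl)-7-methoxy-6,8-dimethylchroman-4-one | COc1ccc(cc1O)[C@@H]2CC(=O)c3c(O)c(C)c(OC)c(C)c3O2 | intermediate
15 | Fremy's salt, potassium nitrosodisulfonate (KSO3)2NO | [K+].[K+].[O]N(S(=O)(=O)[O-])S(=O)(=O)[O-] | starting material
16 | 2-[(2S)-5-hydroxy-7-methoxy-6,8-dimethyl-4-oxochroman-2-yl]-5-methoxycyclohexa-2,5-diene-1,4-dione (CNP0208927.1) | COC1=CC(=O)C([C@@H]2CC(=O)c3c(O)c(C)c(OC)c(C)c3O2)=CC1=O | target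

## Step count and least certain steps

Total step count: 7. Longest linear sequence: 7 steps, from 1 to 16.

Step 5 (key step). The coupling may stall after the first methyl transfer, because methyl leaves tin slowly and each arylpalladium intermediate is flanked by two oxygen substituents; this gives time for reductive loss of iodine. Prolonged heating to force the second coupling invites acetate loss and, through traces of base, opening of ring C. The fallback leaves step 4 out and couples the iodophenol as its zinc phenoxide. It sets out from 8: MeZnCl (commercial THF solution, 5 equiv, the first of which deprotonates the 5-OH) and Pd(dppf)Cl2, [1,1'-bis(diphenylphosphino)ferrocene]dichloropalladium, a divalent palladium precatalyst reduced in the flask to zerovalent palladium, in THF at rt to 50 °C (Negishi coupling). This should give (2S)-2-(3-acetoxy-4-methoxyphenyl)-5-hydroxy-7-methoxy-6,8-dimethylchroman-4-one F1. NH4OAc in MeOH then removes the one acetate, and the route is rejoined at 14. The change is one of approach: zinc transmetalates fast below 50 °C, the 5-O-acetyl group disappears from the plan, and a chelating diphosphine leaves no free phosphine.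

Step 3. The second iodination may be slow, because the first iodine deactivates ring A and the chelated 5-OH is only a moderate activator. Forcing it with acid or excess reagent lets substitution spill over to ring B, and C–I bonds on so electron-rich a ring can be lost again on work-up. The fallback halogenates with bromine and adapts the coupling. It sets out from 5: NBS (2.1 equiv) in MeCN at 0 °C should give (2S)-2-(3-acetoxy-4-methoxyphenyl)-6,8-dibromo-5-hydroxy-7-methoxychroman-4-one F2. Ac2O, pyridine and DMAP should then give (2S)-5-acetoxy-2-(3-acetoxy-4-methoxyphenyl)-6,8-dibromo-7-methoxychroman-4-one F3. A Negishi coupling with MeZnCl under Pd(OAc)2 (reduced in the flask to zerovalent palladium) and SPhos (2-dicyclohexylphosphino-2',6'-dimethoxybiphenyl) in THF at 60 °C rejoins the route at 12.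

Step 1. Methylation may run on to O3', or select poorly between O7 and O3', because the phenoxide of the less acidic 3'-OH is the more nucleophilic one. The fallback replaces acidity control by protecting-group control. It sets out from 1: Ac2O, pyridine and DMAP should give (2S)-5,7-diacetoxy-2-(3-acetoxy-4-methoxyphenyl)chroman-4-one F4. PhSH and imidazole in NMP at 0 °C cleave only the acetate para to the carbonyl and should give (2S)-5-acetoxy-2-(3-acetoxy-4-methoxyphenyl)-7-hydroxychroman-4-one F5. Mitsunobu methylation (MeOH, PPh3, DIAD) of the single free phenol should give (2S)-5-acetoxy-2-(3-acetoxy-4-methoxyphenyl)-7-methoxychroman-4-one F6. NH4OAc in MeOH removes both acetates, and the route is rejoined at 3.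

Step 7. Hydrogen abstraction from the guaiacol-type phenol may be slow, and the methoxyquinone may be over-oxidised or attacked by nucleophiles in the aqueous medium. The fallback changes the oxidant class from a stoichiometric nitroxyl radical to aerobic cobalt catalysis. It sets out from 14: Co(salen), N,N'-bis(salicylidene)ethylenediaminocobalt, a complex of divalent cobalt (15 mol %), under O2 (1 atm) in DMF at rt, where a cobalt-bound superoxide delivers oxygen to the para carbon. It arrives directly at 16 and makes no new compound.

## Further compounds

F1 | step 5 | (2S)-2-(3-acetoxy-4-methoxyphenyl)-5-hydroxy-7-methoxy-6,8-dimethylchroman-4-one | COc1ccc(cc1OC(C)=O)[C@@H]2CC(=O)c3c(O)c(C)c(OC)c(C)c3O2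
F2 | step 3 | (2S)-2-(3-acetoxy-4-methoxyphenyl)-6,8-dibromo-5-hydroxy-7-methoxychroman-4-one | COc1ccc(cc1OC(C)=O)[C@@H]2CC(=O)c3c(O)c(Br)c(OC)c(Br)c3O2
F3 | step 3 | (2S)-5-acetoxy-2-(3-acetoxy-4-methoxyphenyl)-6,8-dibromo-7-methoxychroman-4-one | COc1ccc(cc1OC(C)=O)[C@@H]2CC(=O)c3c(OC(C)=O)c(Br)c(OC)c(Br)c3O2
F4 | step 1 | (2S)-5,7-diacetoxy-2-(3-acetoxy-4-methoxyphenyl)chroman-4-one | COc1ccc(cc1OC(C)=O)[C@@H]2CC(=O)c3c(OC(C)=O)cc(OC(C)=O)cc3O2
F5 | step 1 | (2S)-5-acetoxy-2-(3-acetoxy-4-methoxyphenyl)-7-hydroxychroman-4-one | COc1ccc(cc1OC(C)=O)[C@@H]2CC(=O)c3c(OC(C)=O)cc(O)cc3O2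
F6 | step 1 | (2S)-5-acetoxy-2-(3-acetoxy-4-methoxyphenyl)-7-methoxychroman-4-one | COc1ccc(cc1OC(C)=O)[C@@H]2CC(=O)c3c(OC(C)=O)cc(OC)cc3O2
F0 | step 7 | none | none
A1 | alternative 1 | methyl (3S)-3-[3-(benzyloxy)-4-methoxyphenyl]-3-(5-hydroxy-3-methoxy-2,4-dimethylphenoxy)propanoate | COC(=O)C[C@H](Oc1cc(O)c(C)c(OC)c1C)c1ccc(OC)c(OCc2ccccc2)c1
A2 | alternative 1 | methyl (3S)-3-[3-(benzyloxy)-4-methoxyphenyl]-3-[(2-methyl-3-oxocyclobut-1-en-1-yl)oxy]propanoate | COC(=O)C[C@H](OC1=C(C)C(=O)C1)c1ccc(OC)c(OCc2ccccc2)c1
A3 | alternative 1 | 1-methoxyprop-1-yne | COC#CC
A4 | alternative 2 | (2S)-5-(benzyloxy)-2-(2-hydroxy-4,5-dimethoxyphenyl)-7-methoxy-6,8-dimethylchroman-4-one | COc1cc(O)c(cc1OC)[C@@H]2CC(=O)c3c(OCc4ccccc4)c(C)c(OC)c(C)c3O2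
A5 | alternative 2 | (2S)-5-(benzyloxy)-2-ethynyl-7-methoxy-6,8-dimethylchroman-4-one | C#C[C@@H]1CC(=O)c2c(OCc3ccccc3)c(C)c(OC)c(C)c2O1
A6 | alternative 2 | pentacarbonyl[methoxy(1-methoxyvinyl)carbene]chromium | COC(=C)C(OC)=[Cr](=C=O)(=C=O)(=C=O)(=C=O)=C=O
A7 | alternative 3 | (2S,4S)-5-(benzyloxy)-2-[3-(benzyloxy)-4-methoxyphenyl]-7-methoxy-6,8-dimethylchroman-4-ol | COc1ccc(cc1OCc1ccccc1)[C@@H]2C[C@H](O)c3c(OCc4ccccc4)c(C)c(OC)c(C)c3O2
A8 | alternative 3 | (1S,3S)-1-[6-(benzyloxy)-2-bromo-4-methoxy-3,5-dimethylphenyl]-3-[3-(benzyloxy)-4-methoxyphenyl]propane-1,3-diol | COc1ccc(cc1OCc1ccccc1)[C@@H](O)C[C@H](O)c1c(OCc2ccccc2)c(C)c(OC)c(C)c1Br
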